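**Assumption:** the target SMILES carries no stereocentre or other stereogenic element, so the compound is achiral and no enantiocontrol is needed. The only stereocentre on the route (carbinol 9, racemic) is destroyed in step 6.

## Retrosynthetic overview

1. Digriseophene A 15 comes from bis-benzyl ether 14 by double O-debenzylation; the ring-B phenols stay masked during the coupling.
2. The central ArCH2–Ar bond of 14 comes from an intermolecular Michael addition of acylphloroglucinol 11 to o-quinone methide 13, released from Mannich base 12 (11 + Eschenmoser's salt).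
3. Monomer 11 comes from aryllithium 8 (ortho-lithiation of bis-MOM 5-methoxyresorcinol 7) and aldehyde 5, followed by oxidation and MOM removal.
4. Aldehyde 5 comes from orcinol 1 by Vilsmeier formylation, 4-O-benzylation and 2-O-methylation.
5. No ring is constructed: ring B is bought as orcinol and ring A as 5-methoxyresorcinol. Ring B is elaborated first, then joined to ring A, then the benzophenone is dimerised.

## Route

Step 1
Reactants: 1 orcinol (5-methylbenzene-1,3-diol)
Product: 3 2,4-dihydroxy-6-methylbenzaldehyde, via aryl iminium chloride 2 (not isolated)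
Conditions: POCl3 (1.2 equiv), DMF, 0 °C → rt; then H2O, 50 °C
Reagents that add atoms: N,N-dimethylformamide CN(C)C=O (formyl carbon); water O (aldehyde oxygen)
Why: Vilsmeier–Haack formylation; the chloroiminium attacks the position para to one OH and ortho to the other (next to the methyl) in preference to the crowded site between both hydroxyls, and hydrolysis of the iminium gives the aldehyde.

Step 2
Reactants: 3 2,4-dihydroxy-6-methylbenzaldehyde
Product: 4 4-(benzyloxy)-2-hydroxy-6-methylbenzaldehyde
Conditions: BnBr (1.05 equiv), NaHCO3 (1.5 equiv), KI (cat.), MeCN, 80 °C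
Reagents that add atoms: benzyl bromide BrCc1ccccc1
Why: Williamson etherification; the 2-OH is hydrogen-bonded to the aldehyde, so the free and more acidic 4-OH is alkylated selectively with a weak base.

Step 3
Reactants: 4 4-(benzyloxy)-2-hydroxy-6-methylbenzaldehyde
Product: 5 4-(benzyloxy)-2-methoxy-6-methylbenzaldehyde
Conditions: MeI (2 equiv), K2CO3, DMF, rt → 40 °C
Reagents that add atoms: iodomethane CI
Why: Williamson O-methylation of the remaining chelated phenol under the stronger K2CO3/DMF conditions; nothing else in the molecule can be alkylated.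

Step 4
Reactants: 6 5-methoxyresorcinol (5-methoxybenzene-1,3-diol)
Product: 7 1-methoxy-3,5-bis(methoxymethoxy)benzene
Conditions: NaH (2.4 equiv), MOMCl (2.4 equiv), DMF, 0 °C → rt
Reagents that add atoms: chloromethyl methyl ether COCCl
Why: MOM acetal protection of both phenols; MOM is a strong ortho-lithiation director and is later removed by mild acid without touching benzyl or methyl ethers.

Step 5
Reactants: 7 1-methoxy-3,5-bis(methoxymethoxy)benzene (1.3 equiv); 5 4-(benzyloxy)-2-methoxy-6-methylbenzaldehyde
Product: 9 [4-(benzyloxy)-2-methoxy-6-methylphenyl][4-methoxy-2,6-bis(methoxymethoxy)phenyl]methanol (racemic), via aryllithium 8 (not isolated)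
Conditions: n-BuLi (1.25 equiv), TMEDA, THF, 0 °C, 1 h; then 5, −78 °C → rt; H2O quench
Reagents that add atoms: none
Why: directed ortho-metalation at the carbon flanked by two OMOM groups (stronger, cooperative directors than OMe), then 1,2-addition of the aryllithium to the aldehyde; the new carbinol centre is racemic and is removed in step 6.

Step 6
Reactants: 9 [4-(benzyloxy)-2-methoxy-6-methylphenyl][4-methoxy-2,6-bis(methoxymethoxy)phenyl]methanol
Product: 10 [4-(benzyloxy)-2-methoxy-6-methylphenyl][4-methoxy-2,6-bis(methoxymethoxy)phenyl]methanone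
Conditions: IBX (1.5 equiv), DMSO, rt
Reagents that add atoms: none
Why: IBX oxidation of the doubly benzylic secondary alcohol to the benzophenone under neutral conditions that leave MOM, benzyl and methyl ethers intact.

Step 7
Reactants: 10 [4-(benzyloxy)-2-methoxy-6-methylphenyl][4-methoxy-2,6-bis(methoxymethoxy)phenyl]methanone
Product: 11 [4-(benzyloxy)-2-methoxy-6-methylphenyl](2,6-dihydroxy-4-methoxyphenyl)methanone
Conditions: conc. HCl (cat.), MeOH, 50 °C
Reagents that add atoms: none
Why: acid-catalysed acetal exchange with methanol cleaves both MOM ethers, while the aryl benzyl ether, the methyl ethers and the hindered ketone are stable.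

Step 8
Reactants: 11 [4-(benzyloxy)-2-methoxy-6-methylphenyl](2,6-dihydroxy-4-methoxyphenyl)methanone
Product: 12 [4-(benzyloxy)-2-methoxy-6-methylphenyl]{3-[(dimethylamino)methyl]-2,6-dihydroxy-4-methoxyphenyl}methanone
Conditions: Eschenmoser's salt (1.0 equiv), CH2Cl2, 0 °C → rt; aq. NaHCO3 work-up
Reagents that add atoms: N,N-dimethylmethyleneiminium iodide C=[N+](C)C.[I-]
Why: Mannich aminomethylation at one of the two equivalent free carbons of the acylphloroglucinol ring (ortho/para to three oxygen donors); the ammonium product is deactivated, so one equivalent stops at mono-substitution, and the acyl-deactivated ring-B ether does not compete.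

Step 9
Reactants: 12 [4-(benzyloxy)-2-methoxy-6-methylphenyl]{3-[(dimethylamino)methyl]-2,6-dihydroxy-4-methoxyphenyl}methanone; 11 [4-(benzyloxy)-2-methoxy-6-methylphenyl](2,6-dihydroxy-4-methoxyphenyl)methanone (3 equiv, excess recovered)
Product: 14 bis{3-[4-(benzyloxy)-2-methoxy-6-methylbenzoyl]-2,4-dihydroxy-6-methoxyphenyl}methane, via o-quinone methide 13 (not isolated)
Conditions: slow addition of 12 to 11, 1,4-dioxane, 100 °C, N2 sweep
Reagents that add atoms: none
Why: thermal loss of dimethylamine from the ortho-hydroxybenzylamine gives the o-quinone methide, which is captured in an intermolecular Michael addition by the free ring carbon of the enolic acylphloroglucinol 11 and re-aromatises to the methylene bridge; excess 11 suppresses oligomers.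

Step 10
Reactants: 14 bis{3-[4-(benzyloxy)-2-methoxy-6-methylbenzoyl]-2,4-dihydroxy-6-methoxyphenyl}methane
Product: 15 Digriseophene A, bis[2,4-dihydroxy-3-(4-hydroxy-2-methoxy-6-methylbenzoyl)-6-methoxyphenyl]methane
Conditions: H2 (1 atm), 10% Pd/C, EtOAc–MeOH, rt, stopped at full conversion
Reagents that add atoms: none
Why: Pd-catalysed hydrogenolysis of the two aryl benzyl ethers; the hydrogen-bonded, tetra-ortho-substituted diaryl ketones and the diarylmethane are inert at 1 atm and rt.

## Compound list

1 | orcinol (5-methylbenzene-1,3-diol) | Cc1cc(O)cc(O)c1 | starting material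
2 | (2,4-dihydroxy-6-methylbenzylidene)dimethyliminium chloride | C[N+](C)=Cc1c(C)cc(O)cc1O.[Cl-] | intermediate
3 | 2,4-dihydroxy-6-methylbenzaldehyde | Cc1cc(O)cc(O)c1C=O | intermediate
4 | 4-(benzyloxy)-2-hydroxy-6-methylbenzaldehyde | Cc1cc(OCc2ccccc2)cc(O)c1C=O | intermediate
5 | 4-(benzyloxy)-2-methoxy-6-methylbenzaldehyde | COc1cc(OCc2ccccc2)cc(C)c1C=O | intermediate
6 | 5-methoxyresorcinol (5-methoxybenzene-1,3-diol) | COc1cc(O)cc(O)c1 | starting material
7 | 1-methoxy-3,5-bis(methoxymethoxy)benzene | COCOc1cc(OC)cc(OCOC)c1 | intermediate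
8 | [4-methoxy-2,6-bis(methoxymethoxy)phenyl]lithium | [Li]c1c(OCOC)cc(OC)cc1OCOC | intermediate
9 | [4-(benzyloxy)-2-methoxy-6-methylphenyl][4-methoxy-2,6-bis(methoxymethoxy)phenyl]methanol (racemic) | COCOc1cc(OC)cc(OCOC)c1C(O)c1c(C)cc(OCc2ccccc2)cc1OC | intermediate
10 | [4-(benzyloxy)-2-methoxy-6-methylphenyl][4-methoxy-2,6-bis(methoxymethoxy)phenyl]methanone | COCOc1cc(OC)cc(OCOC)c1C(=O)c1c(C)cc(OCc2ccccc2)cc1OC | intermediate
11 | [4-(benzyloxy)-2-methoxy-6-methylphenyl](2,6-dihydroxy-4-methoxyphenyl)methanone | COc1cc(O)c(C(=O)c2c(C)cc(OCc3ccccc3)cc2OC)c(O)c1 | intermediate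
12 | [4-(benzyloxy)-2-methoxy-6-methylphenyl]{3-[(dimethylamino)methyl]-2,6-dihydroxy-4-methoxyphenyl}methanone | COc1cc(O)c(C(=O)c2c(C)cc(OCc3ccccc3)cc2OC)c(O)c1CN(C)C | intermediate
13 | 2-[4-(benzyloxy)-2-methoxy-6-methylbenzoyl]-3-hydroxy-5-methoxy-6-methylidenecyclohexa-2,4-dien-1-one (o-quinone methide) | C=C1C(=O)C(C(=O)c2c(C)cc(OCc3ccccc3)cc2OC)=C(O)C=C1OC | intermediate
14 | bis{3-[4-(benzyloxy)-2-methoxy-6-methylbenzoyl]-2,4-dihydroxy-6-methoxyphenyl}methane | COc1cc(O)c(C(=O)c2c(C)cc(OCc3ccccc3)cc2OC)c(O)c1Cc1c(OC)cc(O)c(C(=O)c2c(C)cc(OCc3ccccc3)cc2OC)c1O | intermediate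
15 | Digriseophene A (achiral) | COc1cc(O)c(C(=O)c2c(C)cc(O)cc2OC)c(O)c1Cc1c(OC)cc(O)c(C(=O)c2c(C)cc(O)cc2OC)c1O | target

## Summary

Total step count: 10.
Longest linear sequence: 9 steps (1 → 15 through steps 1, 2, 3, 5, 6, 7, 8, 9, 10); step 4 is the one-step ring-A branch.

Three steps most likely to fail:

**Step 5** (site of lithiation on 7, and addition to a di-ortho-substituted aldehyde). The fallback sets out from aldehyde 5 and comes back to the route at 11; it removes the regiochemical question by using a C3-symmetric ring-A precursor and installing the methyl ether last. Commercial phloroglucinol (benzene-1,3,5-triol) is converted with NaH/MOMCl into 1,3,5-tris(methoxymethoxy)benzene F1, whose three ring positions are identical. n-BuLi gives [2,4,6-tris(methoxymethoxy)phenyl]lithium F2, which adds to 5 to give [4-(benzyloxy)-2-methoxy-6-methylphenyl][2,4,6-tris(methoxymethoxy)phenyl]methanol F3. IBX oxidation gives [4-(benzyloxy)-2-methoxy-6-methylphenyl][2,4,6-tris(methoxymethoxy)phenyl]methanone F4, and HCl/MeOH gives [4-(benzyloxy)-2-methoxy-6-methylphenyl](2,4,6-trihydroxyphenyl)methanone F5. The para-hydroxyl, which is the most acidic and the only one not chelated to or flanking the ketone, is then methylated selectively (Me2SO4 1.0 equiv, K2CO3, acetone, rt) to give 11.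

**Step 9** (oligomerisation, since both 12 and 14 keep a free nucleophilic ring carbon, or sluggish amine loss). The fallback sets out from 11 and comes back at 14, bypassing the isolated Mannich base. 11 (2 equiv) is treated with formalin (1 equiv) in aqueous NaOH/MeOH at 0 °C → rt. Lederer–Manasse hydroxymethylation (an aldol-type addition of the phenolate to formaldehyde) gives [4-(benzyloxy)-2-methoxy-6-methylphenyl][2,6-dihydroxy-3-(hydroxymethyl)-4-methoxyphenyl]methanone F6. F6 loses water in the flask to the same o-quinone methide 13, which the second phenolate traps to give 14.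

**Step 10** (incomplete double debenzylation or poor solubility of the polyphenolic dimer, with a small risk of ketone over-reduction on long exposure). The fallback sets out from 11 and comes back at 15, moving the deprotection ahead of the coupling so that the last step is the bond-forming one. Any over-reduced material would be removed at the monomer stage rather than lost from the dimer. Hydrogenolysis of 11 (H2, Pd/C) gives (2,6-dihydroxy-4-methoxyphenyl)(4-hydroxy-2-methoxy-6-methylphenyl)methanone F7. Eschenmoser's salt converts part of it into {3-[(dimethylamino)methyl]-2,6-dihydroxy-4-methoxyphenyl}(4-hydroxy-2-methoxy-6-methylphenyl)methanone F8. Heating F8 with excess F7 in dioxane releases 2-(4-hydroxy-2-methoxy-6-methylbenzoyl)-3-hydroxy-5-methoxy-6-methylidenecyclohexa-2,4-dien-1-one F9, which is trapped by F7 at the tri-oxygenated ring (more nucleophilic than the acyl-deactivated ring B) to give 15 directly.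

## Further compounds

F1 | step 5 | 1,3,5-tris(methoxymethoxy)benzene | COCOc1cc(OCOC)cc(OCOC)c1
F2 | step 5 | [2,4,6-tris(methoxymethoxy)phenyl]lithium | [Li]c1c(OCOC)cc(OCOC)cc1OCOC
F3 | step 5 | [4-(benzyloxy)-2-methoxy-6-methylphenyl][2,4,6-tris(methoxymethoxy)phenyl]methanol (racemic) | COCOc1cc(OCOC)c(C(O)c2c(C)cc(OCc3ccccc3)cc2OC)c(OCOC)c1
F4 | step 5 | [4-(benzyloxy)-2-methoxy-6-methylphenyl][2,4,6-tris(methoxymethoxy)phenyl]methanone | COCOc1cc(OCOC)c(C(=O)c2c(C)cc(OCc3ccccc3)cc2OC)c(OCOC)c1
F5 | step 5 | [4-(benzyloxy)-2-methoxy-6-methylphenyl](2,4,6-trihydroxyphenyl)methanone | Oc1cc(O)c(C(=O)c2c(C)cc(OCc3ccccc3)cc2OC)c(O)c1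
F6 | step 9 | [4-(benzyloxy)-2-methoxy-6-methylphenyl][2,6-dihydroxy-3-(hydroxymethyl)-4-methoxyphenyl]methanone | COc1cc(O)c(C(=O)c2c(C)cc(OCc3ccccc3)cc2OC)c(O)c1CO
F7 | step 10 | (2,6-dihydroxy-4-methoxyphenyl)(4-hydroxy-2-methoxy-6-methylphenyl)methanone | COc1cc(O)c(C(=O)c2c(C)cc(O)cc2OC)c(O)c1
F8 | step 10 | {3-[(dimethylamino)methyl]-2,6-dihydroxy-4-methoxyphenyl}(4-hydroxy-2-methoxy-6-methylphenyl)methanone | COc1cc(O)c(C(=O)c2c(C)cc(O)cc2OC)c(O)c1CN(C)C
F9 | step 10 | 2-(4-hydroxy-2-methoxy-6-methylbenzoyl)-3-hydroxy-5-methoxy-6-methylidenecyclohexa-2,4-dien-1-one | C=C1C(=O)C(C(=O)c2c(C)cc(O)cc2OC)=C(O)C=C1OC
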